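**Strategy.** The route rests on cutting the bond between the benzylic CH2 of the O–CH2–CH2 ester bridge and C1 of the catechol ring. The key step is a nickel-catalysed reductive cross-electrophile coupling that joins the complete (2S,3S,4S)-dihydropyran core, carried as its 2-bromoethyl ester, to silyl-protected 4-bromocatechol. It exploits the primary CH2–Br carbon next to the acyloxy-bearing CH2 (its radical does not fragment) and the C–Br carbon of the arene. The core is assembled in three steps from methyl coumalate and (S)-but-3-yn-2-ol: ring-opening of the pyranone, thiyl-radical 6-exo cyclization, and vinyl sulfide hydrolysis.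

Key step: step 5

Remark on the chemistry: the exocyclic C=C of the vinyl sulfide from step 2 is expected as an E/Z mixture and is written without a descriptor, because C3 is reset in step 3.

**Step 1**
Reactants: 1 (S)-but-3-yn-2-ol; 2 methyl coumalate; 3 1,2-dibromoethane
Product: 6 1-(2-bromoethyl) 5-methyl (2Z,4E)-4-{[(2S)-but-3-yn-2-yloxy]methylidene}pent-2-enedioate, via sodium alkoxide 4 (not isolated), via sodium dienoate 5 (not isolated)
Conditions: NaH (1.0 equiv), THF, −20 °C; add 2, −20 to 0 °C; then DMF, 3 (10 equiv), 45 °C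
Reagents that add atoms: none
Why: Alkoxide 4 should add to C6 of the pyranone, the acrylate β-carbon that carries the ring oxygen as a vinylogous acyloxy leaving group (1,6-addition and ring-opening, a nucleophilic vinylic substitution of the kind known for methanol and amines on coumalates); the C2 stereocentre comes in unchanged from 1, the enol ether geometry is retained, and carboxylate 5 is esterified in the same flask by SN2 alkylation with excess 3.

**Step 2**
Reactants: 6 1-(2-bromoethyl) 5-methyl (2Z,4E)-4-{[(2S)-but-3-yn-2-yloxy]methylidene}pent-2-enedioate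
Product: 7 methyl (2S,4R)-4-[2-(2-bromoethoxy)-2-oxoethyl]-2-methyl-3-[(phenylsulfanyl)methylidene]-3,4-dihydro-2H-pyran-5-carboxylate
Conditions: PhSH (1.1 equiv, syringe pump), Et3B (0.3 equiv), air, toluene (0.01 M), rt
Reagents that add atoms: thiophenol, Sc1ccccc1
Why: Thiyl-radical addition–cyclization of a 1,7-enyne: PhS• adds to the terminal alkyne carbon, the C3 vinyl radical closes 6-exo-trig onto C4 (the enoate β-carbon, the only alkene carbon the O1–C6=C5 tether lets it reach) and the α-ester radical takes hydrogen from PhSH; C4 should form trans to the C2 methyl because allylic 1,3-strain from the exocyclic C3=CH–SPh bond lets only one flanking substituent lie pseudoequatorial while 1,3-diaxial strain excludes both axial; room-temperature initiation avoids the propargyl Claisen rearrangement.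

**Step 3**
Reactants: 7 methyl (2S,4R)-4-[2-(2-bromoethoxy)-2-oxoethyl]-2-methyl-3-[(phenylsulfanyl)methylidene]-3,4-dihydro-2H-pyran-5-carboxylate
Product: 8 methyl (2S,3S,4S)-4-[2-(2-bromoethoxy)-2-oxoethyl]-3-formyl-2-methyl-3,4-dihydro-2H-pyran-5-carboxylate
Conditions: HgCl2 (1.5 equiv), MeCN/H2O (4:1), 45 °C
Reagents that add atoms: water, O
Why: Hydrolysis of the vinyl sulfide assisted by divalent mercury (C3 protonation, thionium ion, water addition, loss of thiolate) unveils the aldehyde, and under the acid released C3 should equilibrate through the enol to the more stable epimer with the formyl group trans to the C4 acetate arm, the arrangement of elenolic acid, which is the 3S centre.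

**Step 4**
Reactants: 9 4-bromobenzene-1,2-diol
Product: 10 [(4-bromo-1,2-phenylene)bis(oxy)]bis(tert-butyldimethylsilane)
Conditions: TBSCl (2.4 equiv), imidazole (5 equiv), DMF, rt
Reagents that add atoms: tert-butyldimethylsilyl chloride, CC(C)(C)[Si](C)(C)Cl
Why: Imidazole-promoted silyl ether formation on both phenols masks the catechol against nickel chelation and oxidation in the coupling.

**Step 5**
Reactants: 8 methyl (2S,3S,4S)-4-[2-(2-bromoethoxy)-2-oxoethyl]-3-formyl-2-methyl-3,4-dihydro-2H-pyran-5-carboxylate; 10 [(4-bromo-1,2-phenylene)bis(oxy)]bis(tert-butyldimethylsilane)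
Product: 11 methyl (2S,3S,4S)-4-(2-{2-[3,4-bis(tert-butyldimethylsilyloxy)phenyl]ethoxy}-2-oxoethyl)-3-formyl-2-methyl-3,4-dihydro-2H-pyran-5-carboxylate
Conditions: NiBr2·glyme (10 mol %), 4,4′-di-tert-butyl-2,2′-bipyridine (12 mol %), Mn powder (3 equiv), 10 (1.5 equiv), DMA, 40 °C
Reagents that add atoms: none
Why: Aryl bromide 10 adds oxidatively to zerovalent nickel to give an aryl nickel bromide (divalent nickel), while a monovalent nickel species abstracts bromine from 8 to give the primary 2-(acyloxy)ethyl radical; capture of this radical gives an aryl alkyl complex of trivalent nickel that reductively eliminates the CH2–C(aryl) bond, and manganese returns nickel to its low oxidation state. The closest known reaction type is the nickel-catalysed reductive cross-electrophile coupling of aryl bromides with primary alkyl bromides. No ring is closed and no stereocentre is created; C2, C3 and C4 are only carried through. The step needs cross- over homo-coupling, which the two different activation modes (two-electron oxidative addition at the sp2 C–Br bond, halogen abstraction at the sp3 C–Br bond) should secure. It also needs the bromoethyl ester to survive, which is why manganese is used: it does not insert into the C–Br bond, so no β-acyloxy alkyl-metal species that could expel the carboxylate is formed, and the β-acyloxy radical itself does not fragment. The conditions are free of base, so the epimerizable C3 aldehyde and the enol ether ester should be left alone.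

**Step 6**
Reactants: 11 methyl (2S,3S,4S)-4-(2-{2-[3,4-bis(tert-butyldimethylsilyloxy)phenyl]ethoxy}-2-oxoethyl)-3-formyl-2-methyl-3,4-dihydro-2H-pyran-5-carboxylate
Product: 12 methyl (2S,3S,4S)-4-{2-[2-(3,4-dihydroxyphenyl)ethoxy]-2-oxoethyl}-3-formyl-2-methyl-3,4-dihydro-2H-pyran-5-carboxylate (CNP0172886.2)
Conditions: HF·pyridine, pyridine, THF, 0 °C
Reagents that add atoms: none
Why: Fluoride-mediated desilylation of the two aryl silyl ethers under buffered, non-basic conditions should leave both esters, the enol ether and the C3 aldehyde untouched and creates no stereocentre.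

**Compound list**
1 | (S)-but-3-yn-2-ol | C#C[C@H](C)O | starting material
2 | methyl coumalate (methyl 2-oxo-2H-pyran-5-carboxylate) | COC(=O)C1=COC(=O)C=C1 | starting material
3 | 1,2-dibromoethane | BrCCBr | starting material
4 | sodium (S)-but-3-yn-2-olate | C#C[C@H](C)[O-].[Na+] | intermediate
5 | sodium (2Z,4E)-4-{[(2S)-but-3-yn-2-yloxy]methylidene}-5-methoxy-5-oxopent-2-enoate | C#C[C@H](C)O/C=C(C(=O)OC)\C=C/C(=O)[O-].[Na+] | intermediate
6 | 1-(2-bromoethyl) 5-methyl (2Z,4E)-4-{[(2S)-but-3-yn-2-yloxy]methylidene}pent-2-enedioate | C#C[C@H](C)O/C=C(C(=O)OC)\C=C/C(=O)OCCBr | intermediate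
7 | methyl (2S,4R)-4-[2-(2-bromoethoxy)-2-oxoethyl]-2-methyl-3-[(phenylsulfanyl)methylidene]-3,4-dihydro-2H-pyran-5-carboxylate (2-methyl and 4-side chain trans; exocyclic C=C as E/Z mixture) | COC(=O)C1=CO[C@@H](C)C(=CSc2ccccc2)[C@@H]1CC(=O)OCCBr | intermediate
8 | methyl (2S,3S,4S)-4-[2-(2-bromoethoxy)-2-oxoethyl]-3-formyl-2-methyl-3,4-dihydro-2H-pyran-5-carboxylate | COC(=O)C1=CO[C@@H](C)[C@@H](C=O)[C@@H]1CC(=O)OCCBr | intermediate
9 | 4-bromobenzene-1,2-diol | Oc1ccc(Br)cc1O | starting material
10 | [(4-bromo-1,2-phenylene)bis(oxy)]bis(tert-butyldimethylsilane) | CC(C)(C)[Si](C)(C)Oc1ccc(Br)cc1O[Si](C)(C)C(C)(C)C | intermediate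
11 | methyl (2S,3S,4S)-4-(2-{2-[3,4-bis(tert-butyldimethylsilyloxy)phenyl]ethoxy}-2-oxoethyl)-3-formyl-2-methyl-3,4-dihydro-2H-pyran-5-carboxylate | COC(=O)C1=CO[C@@H](C)[C@@H](C=O)[C@@H]1CC(=O)OCCc2ccc(O[Si](C)(C)C(C)(C)C)c(O[Si](C)(C)C(C)(C)C)c2 | intermediate
12 | methyl (2S,3S,4S)-4-{2-[2-(3,4-dihydroxyphenyl)ethoxy]-2-oxoethyl}-3-formyl-2-methyl-3,4-dihydro-2H-pyran-5-carboxylate | COC(=O)C1=CO[C@@H](C)[C@@H](C=O)[C@@H]1CC(=O)OCCc1ccc(O)c(O)c1 | target

**Total step count:** 6
**Longest linear sequence:** 5 steps (steps 1, 2, 3, 5, 6)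

**Steps most likely to fail**

Step 1. The alkoxide may attack the lactone carbonyl or the methyl ester instead of C6, so that the ring opens with the wrong connectivity. The fallback sets out from compound 2 and comes back at compound 7. Morpholine, a nitrogen nucleophile for which 1,6-addition and ring-opening of coumalates is the rule, opens 2 to (2E,4E)-4-(methoxycarbonyl)-5-(morpholin-4-yl)penta-2,4-dienoic acid F1. Alkylation of its potassium salt with 3 (K2CO3, DMF) gives 1-(2-bromoethyl) 5-methyl (2E,4E)-4-(morpholin-4-ylmethylidene)pent-2-enedioate F2. Acid-mediated exchange of the vinylogous carbamate nitrogen for alcohol 1 (CF3CO2H, excess 1, toluene, 60 °C; C-protonation, alcohol addition, loss of morpholinium) gives 1-(2-bromoethyl) 5-methyl (2E,4E)-4-{[(2S)-but-3-yn-2-yloxy]methylidene}pent-2-enedioate F3, the 2E isomer of 6. F3 is cyclized under the conditions of step 2 to 7, since the geometry of that double bond disappears on ring closure.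

Step 2. Hydrogen transfer from the thiol to the vinyl radical may outrun ring closure, a second thiol may add to the vinyl sulfide, or facial control at C4 may be insufficient. The fallback sets out from compound 6 and comes back at compound 8. Anti-Markovnikov hydration of the terminal alkyne (CpRu(MeCN)3PF6, 5,5′-bis(trifluoromethyl)-2,2′-bipyridine, aqueous N-methylpyrrolidone) gives 1-(2-bromoethyl) 5-methyl (2Z,4E)-4-({[(2S)-4-oxobutan-2-yl]oxy}methylidene)pent-2-enedioate F4. An enamine-mediated intramolecular Michael addition (pyrrolidine, benzoic acid, CHCl3, rt) then closes the C3–C4 bond 6-exo and gives 8 directly, with the formyl group settling trans to the C4 arm.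

Step 5. The 2-bromoethyl ester may be lost reductively as ethene and carboxylate through a β-acyloxy alkyl-metal species, or the aryl group may be transferred to the aldehyde. The fallback sets out from compounds 8 and 10 and comes back at compound 11; it forms the same bond by aryl-radical addition instead. The liability is used as a deprotection: Zn dust with NaI in DMF cleaves the 2-haloethyl ester of 8 to 2-[(2S,3S,4S)-3-formyl-5-(methoxycarbonyl)-2-methyl-3,4-dihydro-2H-pyran-4-yl]acetic acid F5 (elenolic acid). Transvinylation with vinyl acetate (Pd(OAc)2, 1,10-phenanthroline, 60 °C) gives methyl (2S,3S,4S)-4-[2-(ethenyloxy)-2-oxoethyl]-3-formyl-2-methyl-3,4-dihydro-2H-pyran-5-carboxylate F6. Copper-catalysed halogen exchange on 10 (CuI, N,N′-dimethylethylenediamine, NaI, dioxane, 110 °C) gives [(4-iodo-1,2-phenylene)bis(oxy)]bis(tert-butyldimethylsilane) F7. Photoredox anti-Markovnikov hydroarylation of F6 with F7 (10-phenylphenothiazine, cyclohexanethiol, HCO2Na, DMSO/H2O, blue light) then gives 11: the aryl radical adds to the terminal CH2 of the vinyl ester and the α-acyloxy radical takes hydrogen from the thiol.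

**Further compounds**
F1 | step 1 | (2E,4E)-4-(methoxycarbonyl)-5-(morpholin-4-yl)penta-2,4-dienoic acid | C1COCCN1/C=C(C(=O)OC)\C=C\C(=O)O
F2 | step 1 | 1-(2-bromoethyl) 5-methyl (2E,4E)-4-(morpholin-4-ylmethylidene)pent-2-enedioate | C1COCCN1/C=C(C(=O)OC)\C=C\C(=O)OCCBr
F3 | step 1 | 1-(2-bromoethyl) 5-methyl (2E,4E)-4-{[(2S)-but-3-yn-2-yloxy]methylidene}pent-2-enedioate | C#C[C@H](C)O/C=C(C(=O)OC)\C=C\C(=O)OCCBr
F4 | step 2 | 1-(2-bromoethyl) 5-methyl (2Z,4E)-4-({[(2S)-4-oxobutan-2-yl]oxy}methylidene)pent-2-enedioate | O=CC[C@H](C)O/C=C(C(=O)OC)\C=C/C(=O)OCCBr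
F5 | step 5 | 2-[(2S,3S,4S)-3-formyl-5-(methoxycarbonyl)-2-methyl-3,4-dihydro-2H-pyran-4-yl]acetic acid | COC(=O)C1=CO[C@@H](C)[C@@H](C=O)[C@@H]1CC(=O)O
F6 | step 5 | methyl (2S,3S,4S)-4-[2-(ethenyloxy)-2-oxoethyl]-3-formyl-2-methyl-3,4-dihydro-2H-pyran-5-carboxylate | COC(=O)C1=CO[C@@H](C)[C@@H](C=O)[C@@H]1CC(=O)OC=C
F7 | step 5 | [(4-iodo-1,2-phenylene)bis(oxy)]bis(tert-butyldimethylsilane) | CC(C)(C)[Si](C)(C)Oc1ccc(I)cc1O[Si](C)(C)C(C)(C)C
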